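**Retrosynthetic overview**

- The strategy rests on the C9(O)–C10(CO2Me)=C1 corner of the ten-membered ring: C9 is taken as the carbonyl carbon of a cyclooct-4-enone (ring C2–C9), and C10/C1 as the two alkyne carbons of methyl propiolate, inserted into the C9–C2 bond by [2+2] cycloaddition and opening of the cyclobutene.
- From the ten-membered keto ester the endgame is C9 reduction, lactone α-methylenation (C13), O9 acetate, O8 isobutyrate and release of O15.
- The cyclooctenone comes from ring-closing metathesis at C4=C5; its open-chain ketone comes from a terminal alkyne (C9≡C2) and a 2-substituted allyl alcohol (C3, C4, C15) by gold-catalysed hydroalkoxylation and Claisen rearrangement.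
- C8 is set by asymmetric transfer hydrogenation of an alkynyl ketone; C6, C7 and the trans-lactone come from an Evans syn-aldol of a succinyl imide with acrolein.
- Ring order: γ-lactone, then the eight-membered ring, then (through a transient cyclobutene) the ten-membered ring.

Key step: step 12

Remark: locants C1–C15 are those of the germacranolide skeleton (ring C1–C10; C11–C13 lactone carbons; C14 ester carbon; C15 hydroxymethyl carbon); TBS = tert-butyldimethylsilyl, TES = triethylsilyl, PMB = 4-methoxybenzyl; the 6,12-lactone is assumed not to shift to O8 or O9 under the near-neutral conditions used while those hydroxyls are free.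

**Route**

Step 1
Reactants: 1 (S)-4-benzyl-1,3-oxazolidin-2-one; 2 methyl 4-chloro-4-oxobutanoate
Product: 3 (S)-4-benzyl-3-(4-methoxy-4-oxobutanoyl)-1,3-oxazolidin-2-one
Conditions: n-BuLi, THF, −78 °C; then 2, −78 → 0 °C
Reagents that add atoms: none
Why: N-acylation of the lithiated oxazolidinone by the acid chloride (imide formation) is much faster than attack on the methyl ester and creates no stereocentre.

Step 2
Reactants: 3 succinyl imide; 4 acrolein
Product: 6 lactone imide (S)-4-benzyl-3-[(2R,3S)-2-ethenyl-5-oxooxolane-3-carbonyl]-1,3-oxazolidin-2-one, via hydroxy ester 5 (not isolated)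
Conditions: Bu2BOTf, i-Pr2NEt, CH2Cl2, 0 °C; 4, −78 → 0 °C; H2O2, MeOH, pH 7 buffer; then TsOH (cat.), CH2Cl2, 23 °C
Reagents that add atoms: none
Why: Evans syn-aldol reaction: the (Z)-boron enolate, formed only on the imide side, adds to acrolein through a chair transition state on the face left open by the benzyl group, which should set C7 (S) and C6 (R) syn, and acid then closes the γ-hydroxy ester 5 to the trans-lactone (5-exo-trig acyl substitution).

Step 3
Reactants: 6 lactone imide
Product: 7 (2R,3S)-2-ethenyl-5-oxooxolane-3-carboxylic acid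
Conditions: LiOH, H2O2, THF–H2O, 0 °C; Na2SO3; HCl to pH 2
Reagents that add atoms: hydrogen peroxide (as LiOOH), OO
Why: Lithium hydroperoxide attacks the exocyclic imide carbonyl selectively (standard auxiliary hydrolysis), any opened lactone re-closes on acidification, and the trans arrangement at C6/C7 is also the more stable one.

Step 4
Reactants: 7 lactone acid; 8 ethynyltrimethylsilane
Product: 10 ynone (4S,5R)-5-ethenyl-4-[3-(trimethylsilyl)prop-2-ynoyl]oxolan-2-one, via acid chloride 9 (not isolated)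
Conditions: (COCl)2, DMF (cat.), CH2Cl2, 0 → 23 °C; then Me3SiC≡CZnCl (from 8, n-BuLi, ZnCl2, THF, −78 → 0 °C), Pd(PPh3)4 (3 mol%), THF, 0 °C
Reagents that add atoms: oxalyl chloride, O=C(Cl)C(Cl)=O (chlorine of 9 only)
Why: Negishi acylation: fast oxidative addition of zerovalent palladium to the acid chloride and transmetalation with the non-basic alkynylzinc give the ynone without enolising C7 or eliminating the β-acyloxy group, and the fast oxidative addition is relied on to outrun ionisation of the allylic lactone.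

Step 5
Reactants: 10 ynone
Product: 11 propargylic alcohol (4R,5R)-5-ethenyl-4-[(1S)-1-hydroxy-3-(trimethylsilyl)prop-2-yn-1-yl]oxolan-2-one
Conditions: Ru[(S,S)-TsNCH(Ph)CH(Ph)NH](p-cymene) (2 mol%), i-PrOH, 23 °C
Reagents that add atoms: none
Why: Noyori asymmetric transfer hydrogenation of an alkynyl ketone: the (S,S)-catalyst should deliver hydride to give the (8S)-alcohol under neutral conditions, a sense that the Felkin–Anh preference of C7 (attack anti to the C7–C6 bond) is expected to reinforce.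

Step 6
Reactants: 11 propargylic alcohol
Product: 12 silyl ether (4S,5R)-4-[(1S)-1-(tert-butyldimethylsilyloxy)-3-(trimethylsilyl)prop-2-yn-1-yl]-5-ethenyloxolan-2-one
Conditions: t-BuMe2SiOTf, 2,6-lutidine, CH2Cl2, −78 → 0 °C
Reagents that add atoms: tert-butyldimethylsilyl trifluoromethanesulfonate, CC(C)(C)[Si](C)(C)OS(=O)(=O)C(F)(F)F
Why: Silylation with the silyl triflate and a hindered base is reliable for a secondary alcohol and puts on O8 a bulky, non-chelating group that, unlike a propargylic benzyl-type ether, cannot donate hydride to a gold-activated alkyne.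

Step 7
Reactants: 12 silyl ether
Product: 13 terminal alkyne (4S,5R)-4-[(1S)-1-(tert-butyldimethylsilyloxy)prop-2-yn-1-yl]-5-ethenyloxolan-2-one
Conditions: Bu4NF, AcOH, THF, −20 °C
Reagents that add atoms: none
Why: Fluoride-induced protodesilylation cleaves the C(sp)–SiMe3 bond far faster than the hindered secondary O–Si bond, and acetic acid buffering keeps the lactone intact.

Step 8
Reactants: 14 2-methylidenepropane-1,3-diol
Product: 15 2-{[(4-methoxyphenyl)methoxy]methyl}prop-2-en-1-ol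
Conditions: NaH (1 equiv), 14 (3 equiv), THF–DMF, 0 °C; 4-MeOC6H4CH2Cl, Bu4NI (cat.), 23 °C
Reagents that add atoms: 4-methoxybenzyl chloride, COc1ccc(CCl)cc1
Why: Williamson etherification (SN2) with the diol in excess alkylates the monoalkoxide once.

Step 9
Reactants: 13 terminal alkyne; 15 allylic alcohol
Product: 17 diene ketone (4S,5R)-4-[(1S)-1-(TBS-oxy)-5-[(PMB-oxy)methyl]-2-oxohex-5-en-1-yl]-5-ethenyloxolan-2-one, via allyl vinyl ether 16 (not isolated)
Conditions: AuCl(IPr) (5 mol%), AgNTf2 (5 mol%), 15 (4 equiv), 4 Å MS, PhMe, 50 °C; then 110 °C (IPr = 1,3-bis(2,6-diisopropylphenyl)imidazol-2-ylidene)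
Reagents that add atoms: none
Why: Gold-catalysed Markovnikov hydroalkoxylation of the terminal alkyne by 15 puts oxygen on C9 to give the 2-alkoxy-1-alkene 16, whose thermal Claisen [3,3] rearrangement forms C2–C3 and unveils the C9 ketone regiospecifically, with no new stereocentre and no enolate next to the lactone.

Step 10
Reactants: 17 diene ketone
Product: 18 cyclooctenone (3aS,4S,9aR)-4-(TBS-oxy)-8-[(PMB-oxy)methyl]-3,3a,4,6,7,9a-hexahydrocycloocta[b]furan-2,5-dione
Conditions: second-generation Grubbs catalyst RuCl2(=CHPh)(H2IMes)(PCy3) (10 mol%), PhMe (1 mM), 80 °C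
Reagents that add atoms: none
Why: Ring-closing metathesis between the C5 vinyl group and the 1,1-disubstituted C4 alkene closes the eight-membered ring with loss of ethene, the ring size enforcing the ring-cis C4=C5 geometry and the trans-lactone holding the two chains gauche.

Step 11
Reactants: 18 cyclooctenone
Product: 19 silyl enol ether (3aS,4S,9aR)-4-(TBS-oxy)-8-[(PMB-oxy)methyl]-5-(trimethylsilyloxy)-3a,4,7,9a-tetrahydrocycloocta[b]furan-2(3H)-one
Conditions: LiN(SiMe3)2, Me3SiCl, Et3N, THF, −78 °C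
Reagents that add atoms: chlorotrimethylsilane, C[Si](C)(C)Cl
Why: Kinetic enolisation with in situ silylation removes a proton from the unhindered C2 methylene and not from C8, which is shielded by its silyl ether, nor from the less acidic lactone, so the C9=C2 enol ether should form regioselectively.

Step 12
Reactants: 19 silyl enol ether; 20 methyl propiolate
Product: 23 ten-membered alkylidene β-keto ester methyl (3aS,4S,11aR)-4-(TBS-oxy)-10-[(PMB-oxy)methyl]-2,5-dioxo-2,3,3a,4,5,8,9,11a-octahydrocyclodeca[b]furan-6-carboxylate, via siloxycyclobutene 21 (not isolated), via silyl dienol ether 22 (not isolated)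
Conditions: 20 (3 equiv), ZrCl4 (1.2 equiv), CH2Cl2–Et2O, −78 → −30 °C; pH 7 buffer; crude in PhMe, 80 °C; then 1 M HCl, THF, 23 °C
Reagents that add atoms: none
Why: ZrCl4-activated methyl propiolate is attacked at its β-carbon by C2 of the silyl enol ether, and the zirconium allenolate closes onto the C9 silyloxycarbenium ion (4-exo closure), a stepwise [2+2] cycloaddition that forms C2–C1 and C9–C10 and gives the cis-fused siloxycyclobutene 21; this is the known Lewis acid-promoted [2+2] of silyl enol ethers with propiolates. On warming, 21 undergoes thermal conrotatory 4π electrocyclic opening across C9–C2 with the silyloxy group turning outward, so the ten-membered ring is closed by ring expansion driven by cyclobutene strain, not by an end-to-end cyclisation. Aqueous acid cleaves the silyl dienol ether 22, and protonation at C2 through the dienol moves the double bond into conjugation as C1=C10, the ring-cis geometry being expected as the thermodynamic one. No stereocentre is created, and C6, C7 and C8 are untouched because C8 is never enolised. The step needs head-to-tail regioselectivity, which the polarity of the enol ether (nucleophilic C2) and the ynoate (electrophilic CH) secures, and ring closure in preference to silyl transfer to an open Michael adduct, which low temperature and an oxophilic, non-basic Lewis acid favour. The O8 silyl ether and the remote allylic PMB ether are expected to tolerate ZrCl4 at −78 °C.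

Step 13
Reactants: 23 keto ester
Product: 24 allylic alcohol methyl (3aS,4S,5S,11aR)-4-(TBS-oxy)-5-hydroxy-10-[(PMB-oxy)methyl]-2-oxo-2,3,3a,4,5,8,9,11a-octahydrocyclodeca[b]furan-6-carboxylate
Conditions: NaBH4, CeCl3·7H2O, MeOH–THF, −78 °C
Reagents that add atoms: none
Why: Luche reduction: cerium activation directs hydride to the C9 carbonyl (1,2-addition) and not to the doubly activated C1=C10 bond, and with the non-chelating silyloxy group on C8 antiperiplanar to the incoming hydride (polar Felkin–Anh) the 8,9-syn alcohol, (9S), is expected.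

Step 14
Reactants: 24 allylic alcohol
Product: 25 triethylsilyl ether methyl (3aS,4S,5S,11aR)-4-(TBS-oxy)-10-[(PMB-oxy)methyl]-2-oxo-5-(triethylsilyloxy)-2,3,3a,4,5,8,9,11a-octahydrocyclodeca[b]furan-6-carboxylate
Conditions: Et3SiOTf, 2,6-lutidine, CH2Cl2, −78 °C
Reagents that add atoms: triethylsilyl trifluoromethanesulfonate, CC[Si](CC)(CC)OS(=O)(=O)C(F)(F)F
Why: Silylation masks O9 as a triethylsilyl ether that survives the enolate chemistry of the next step and can later be removed in the presence of the O8 TBS ether.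

Step 15
Reactants: 25 triethylsilyl ether
Product: 27 Mannich base methyl (3R,3aS,4S,5S,11aR)-3-[(dimethylamino)methyl]-4-(TBS-oxy)-10-[(PMB-oxy)methyl]-2-oxo-5-(triethylsilyloxy)-2,3,3a,4,5,8,9,11a-octahydrocyclodeca[b]furan-6-carboxylate, via silyl ketene acetal 26 (not isolated)
Conditions: LiN(i-Pr)2, Me3SiCl, THF, −78 °C; then [Me2N=CH2]I, CH2Cl2, 23 °C; NaHCO3 (aq.)
Reagents that add atoms: chlorotrimethylsilane, C[Si](C)(C)Cl (silicon of 26 only); N,N-dimethylmethyleneiminium iodide, C=[N+](C)C.[I-]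
Why: Mannich reaction of a lactone silyl ketene acetal: the lactone α-CH2 is the most acidic C–H and is trapped as it forms (internal quench), which avoids transannular Michael addition to the enoate, and the ketene acetal is then aminomethylated on the face anti to the C7 substituent.

Step 16
Reactants: 27 Mannich base
Product: 29 α-methylene lactone methyl (3aS,4S,5S,11aR)-4-(TBS-oxy)-3-methylidene-10-[(PMB-oxy)methyl]-2-oxo-5-(triethylsilyloxy)-2,3,3a,4,5,8,9,11a-octahydrocyclodeca[b]furan-6-carboxylate, via ammonium iodide 28 (not isolated)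
Conditions: MeI, MeOH, 23 °C; then NaHCO3 (aq.), EtOAc, 23 °C
Reagents that add atoms: iodomethane, CI (methyl of 28 only)
Why: N-methylation turns the amine into a leaving group and mild base induces E1cB elimination to the exocyclic C11=C13 alkene, which also removes the temporary C11 stereocentre.

Step 17
Reactants: 29 α-methylene lactone
Product: 30 C9 alcohol methyl (3aS,4S,5S,11aR)-4-(TBS-oxy)-5-hydroxy-3-methylidene-10-[(PMB-oxy)methyl]-2-oxo-2,3,3a,4,5,8,9,11a-octahydrocyclodeca[b]furan-6-carboxylate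
Conditions: PPTS (cat.), MeOH–CH2Cl2, 0 °C
Reagents that add atoms: none
Why: Acid-catalysed methanolysis cleaves the triethylsilyl ether selectively because it is far more labile than the hindered secondary TBS ether and the PMB ether.

Step 18
Reactants: 30 C9 alcohol
Product: 31 acetate methyl (3aS,4S,5S,11aR)-5-acetoxy-4-(TBS-oxy)-3-methylidene-10-[(PMB-oxy)methyl]-2-oxo-2,3,3a,4,5,8,9,11a-octahydrocyclodeca[b]furan-6-carboxylate
Conditions: Ac2O, pyridine, DMAP (cat.), CH2Cl2, 0 °C
Reagents that add atoms: acetic anhydride, CC(=O)OC(C)=O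
Why: DMAP-catalysed acetylation of the only free hydroxyl is straightforward, since O8 and O15 are still protected.

Step 19
Reactants: 31 acetate
Product: 32 C8 alcohol methyl (3aR,4S,5S,11aR)-5-acetoxy-4-hydroxy-3-methylidene-10-[(PMB-oxy)methyl]-2-oxo-2,3,3a,4,5,8,9,11a-octahydrocyclodeca[b]furan-6-carboxylate
Conditions: HF·pyridine, pyridine, THF, 0 → 23 °C
Reagents that add atoms: none
Why: Buffered fluoride cleaves the remaining silyl ether under weakly acidic conditions that leave the acetate, the PMB ether and the α-methylene lactone intact and do not promote 1,2-acyl shift.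

Step 20
Reactants: 32 C8 alcohol
Product: 33 isobutyrate methyl (3aS,4S,5S,11aR)-5-acetoxy-3-methylidene-4-(2-methylpropanoyloxy)-10-[(PMB-oxy)methyl]-2-oxo-2,3,3a,4,5,8,9,11a-octahydrocyclodeca[b]furan-6-carboxylate
Conditions: (i-PrCO)2O, Et3N, DMAP (cat.), CH2Cl2, 0 °C
Reagents that add atoms: 2-methylpropanoic anhydride, CC(C)C(=O)OC(=O)C(C)C
Why: DMAP-catalysed acylation of the hindered C8 hydroxyl with the anhydride should be faster than base-induced migration of the neighbouring acetate or transacylation of the lactone.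

Step 21
Reactants: 33 isobutyrate
Product: 34 target CNP0242134.2
Conditions: DDQ, CH2Cl2–pH 7 buffer, 0 °C
Reagents that add atoms: none
Why: Oxidative cleavage of the p-methoxybenzyl ether by DDQ (hydride abstraction, then hydrolysis of the oxocarbenium ion) is neutral and should spare the two esters, the α-methylene lactone and the trisubstituted alkenes.

**Compound list**

1 | (S)-4-benzyl-1,3-oxazolidin-2-one | O=C1OC[C@H](Cc2ccccc2)N1 | starting material
2 | methyl 4-chloro-4-oxobutanoate | COC(=O)CCC(=O)Cl | starting material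
3 | (S)-4-benzyl-3-(4-methoxy-4-oxobutanoyl)-1,3-oxazolidin-2-one | COC(=O)CCC(=O)N1C(=O)OC[C@@H]1Cc1ccccc1 | intermediate
4 | acrolein (prop-2-enal) | C=CC=O | starting material
5 | methyl (3S,4R)-3-[(S)-4-benzyl-2-oxo-1,3-oxazolidine-3-carbonyl]-4-hydroxyhex-5-enoate | C=C[C@@H](O)[C@H](CC(=O)OC)C(=O)N1C(=O)OC[C@@H]1Cc1ccccc1 | intermediate (not isolated)
6 | (S)-4-benzyl-3-[(2R,3S)-2-ethenyl-5-oxooxolane-3-carbonyl]-1,3-oxazolidin-2-one | C=C[C@H]1OC(=O)C[C@@H]1C(=O)N1C(=O)OC[C@@H]1Cc1ccccc1 | intermediate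
7 | (2R,3S)-2-ethenyl-5-oxooxolane-3-carboxylic acid | C=C[C@H]1OC(=O)C[C@@H]1C(=O)O | intermediate
8 | ethynyltrimethylsilane | C#C[Si](C)(C)C | starting material
9 | (2R,3S)-2-ethenyl-5-oxooxolane-3-carbonyl chloride | C=C[C@H]1OC(=O)C[C@@H]1C(=O)Cl | intermediate (not isolated)
10 | (4S,5R)-5-ethenyl-4-[3-(trimethylsilyl)prop-2-ynoyl]oxolan-2-one | C=C[C@H]1OC(=O)C[C@@H]1C(=O)C#C[Si](C)(C)C | intermediate
11 | (4R,5R)-5-ethenyl-4-[(1S)-1-hydroxy-3-(trimethylsilyl)prop-2-yn-1-yl]oxolan-2-one | C=C[C@H]1OC(=O)C[C@@H]1[C@H](O)C#C[Si](C)(C)C | intermediate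
12 | (4S,5R)-4-[(1S)-1-(tert-butyldimethylsilyloxy)-3-(trimethylsilyl)prop-2-yn-1-yl]-5-ethenyloxolan-2-one | C=C[C@H]1OC(=O)C[C@@H]1[C@H](O[Si](C)(C)C(C)(C)C)C#C[Si](C)(C)C | intermediate
13 | (4S,5R)-4-[(1S)-1-(tert-butyldimethylsilyloxy)prop-2-yn-1-yl]-5-ethenyloxolan-2-one | C=C[C@H]1OC(=O)C[C@@H]1[C@H](O[Si](C)(C)C(C)(C)C)C#C | intermediate
14 | 2-methylidenepropane-1,3-diol | C=C(CO)CO | starting material
15 | 2-{[(4-methoxyphenyl)methoxy]methyl}prop-2-en-1-ol | C=C(CO)COCc1ccc(OC)cc1 | intermediate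
16 | (4S,5R)-4-[(1S)-1-(TBS-oxy)-2-({2-[(PMB-oxy)methyl]prop-2-en-1-yl}oxy)prop-2-en-1-yl]-5-ethenyloxolan-2-one | C=C[C@H]1OC(=O)C[C@@H]1[C@H](O[Si](C)(C)C(C)(C)C)C(=C)OCC(=C)COCc1ccc(OC)cc1 | intermediate (not isolated)
17 | (4S,5R)-4-[(1S)-1-(TBS-oxy)-5-[(PMB-oxy)methyl]-2-oxohex-5-en-1-yl]-5-ethenyloxolan-2-one | C=C[C@H]1OC(=O)C[C@@H]1[C@H](O[Si](C)(C)C(C)(C)C)C(=O)CCC(=C)COCc1ccc(OC)cc1 | intermediate
18 | (3aS,4S,9aR)-4-(TBS-oxy)-8-[(PMB-oxy)methyl]-3,3a,4,6,7,9a-hexahydrocycloocta[b]furan-2,5-dione (ring-cis C4=C5) | O=C1CC/C(COCc2ccc(OC)cc2)=C\[C@H]2OC(=O)C[C@@H]2[C@@H]1O[Si](C)(C)C(C)(C)C | intermediate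
19 | (3aS,4S,9aR)-4-(TBS-oxy)-8-[(PMB-oxy)methyl]-5-(trimethylsilyloxy)-3a,4,7,9a-tetrahydrocycloocta[b]furan-2(3H)-one | C[Si](C)(C)O/C1=C/C/C(COCc2ccc(OC)cc2)=C\[C@H]2OC(=O)C[C@@H]2[C@@H]1O[Si](C)(C)C(C)(C)C | intermediate (key-step precursor)
20 | methyl propiolate (methyl prop-2-ynoate) | C#CC(=O)OC | starting material
21 | siloxycyclobutene fused across C9–C2 of the eight-membered ring (OSiMe3 on C9, CO2Me on C10, cis ring fusion; the face is not controlled and is immaterial, so C9 and C2 are left open in the SMILES) | COC(=O)C1=CC2C/C(COCc3ccc(OC)cc3)=C\[C@H]3OC(=O)C[C@@H]3[C@H](O[Si](C)(C)C(C)(C)C)C12O[Si](C)(C)C | intermediate (not isolated)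
22 | methyl (3aS,4S,11aR)-4-(TBS-oxy)-10-[(PMB-oxy)methyl]-2-oxo-5-(trimethylsilyloxy)-2,3,3a,4,9,11a-hexahydrocyclodeca[b]furan-6-carboxylate (C9=C10 ring-cis, C1=C2 ring-trans) | C1C(=O)O[C@@H]2/C=C(/COCc3ccc(OC)cc3)C/C=C/C(C(=O)OC)=C(/O[Si](C)(C)C)[C@@H](O[Si](C)(C)C(C)(C)C)[C@@H]12 | intermediate (not isolated)
23 | methyl (3aS,4S,11aR)-4-(TBS-oxy)-10-[(PMB-oxy)methyl]-2,5-dioxo-2,3,3a,4,5,8,9,11a-octahydrocyclodeca[b]furan-6-carboxylate | C1C(=O)O[C@@H]2/C=C(/COCc3ccc(OC)cc3)CC/C=C(/C(=O)OC)C(=O)[C@@H](O[Si](C)(C)C(C)(C)C)[C@@H]12 | intermediate (key-step product)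
24 | methyl (3aS,4S,5S,11aR)-4-(TBS-oxy)-5-hydroxy-10-[(PMB-oxy)methyl]-2-oxo-2,3,3a,4,5,8,9,11a-octahydrocyclodeca[b]furan-6-carboxylate | C1C(=O)O[C@@H]2/C=C(/COCc3ccc(OC)cc3)CC/C=C(/C(=O)OC)[C@H](O)[C@@H](O[Si](C)(C)C(C)(C)C)[C@@H]12 | intermediate
25 | methyl (3aS,4S,5S,11aR)-4-(TBS-oxy)-10-[(PMB-oxy)methyl]-2-oxo-5-(triethylsilyloxy)-2,3,3a,4,5,8,9,11a-octahydrocyclodeca[b]furan-6-carboxylate | C1C(=O)O[C@@H]2/C=C(/COCc3ccc(OC)cc3)CC/C=C(/C(=O)OC)[C@H](O[Si](CC)(CC)CC)[C@@H](O[Si](C)(C)C(C)(C)C)[C@@H]12 | intermediate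
26 | methyl (3aS,4S,5S,11aR)-4-(TBS-oxy)-10-[(PMB-oxy)methyl]-5-(triethylsilyloxy)-2-(trimethylsilyloxy)-3a,4,5,8,9,11a-hexahydrocyclodeca[b]furan-6-carboxylate | C1=C(O[Si](C)(C)C)O[C@@H]2/C=C(/COCc3ccc(OC)cc3)CC/C=C(/C(=O)OC)[C@H](O[Si](CC)(CC)CC)[C@@H](O[Si](C)(C)C(C)(C)C)[C@@H]12 | intermediate (not isolated)
27 | methyl (3R,3aS,4S,5S,11aR)-3-[(dimethylamino)methyl]-4-(TBS-oxy)-10-[(PMB-oxy)methyl]-2-oxo-5-(triethylsilyloxy)-2,3,3a,4,5,8,9,11a-octahydrocyclodeca[b]furan-6-carboxylate | CN(C)C[C@@H]1C(=O)O[C@@H]2/C=C(/COCc3ccc(OC)cc3)CC/C=C(/C(=O)OC)[C@H](O[Si](CC)(CC)CC)[C@@H](O[Si](C)(C)C(C)(C)C)[C@@H]12 | intermediate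
28 | N,N,N-trimethylammonium iodide of 27 | C[N+](C)(C)C[C@@H]1C(=O)O[C@@H]2/C=C(/COCc3ccc(OC)cc3)CC/C=C(/C(=O)OC)[C@H](O[Si](CC)(CC)CC)[C@@H](O[Si](C)(C)C(C)(C)C)[C@@H]12.[I-] | intermediate (not isolated)
29 | methyl (3aS,4S,5S,11aR)-4-(TBS-oxy)-3-methylidene-10-[(PMB-oxy)methyl]-2-oxo-5-(triethylsilyloxy)-2,3,3a,4,5,8,9,11a-octahydrocyclodeca[b]furan-6-carboxylate | C=C1C(=O)O[C@@H]2/C=C(/COCc3ccc(OC)cc3)CC/C=C(/C(=O)OC)[C@H](O[Si](CC)(CC)CC)[C@@H](O[Si](C)(C)C(C)(C)C)[C@@H]12 | intermediate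
30 | methyl (3aS,4S,5S,11aR)-4-(TBS-oxy)-5-hydroxy-3-methylidene-10-[(PMB-oxy)methyl]-2-oxo-2,3,3a,4,5,8,9,11a-octahydrocyclodeca[b]furan-6-carboxylate | C=C1C(=O)O[C@@H]2/C=C(/COCc3ccc(OC)cc3)CC/C=C(/C(=O)OC)[C@H](O)[C@@H](O[Si](C)(C)C(C)(C)C)[C@@H]12 | intermediate
31 | methyl (3aS,4S,5S,11aR)-5-acetoxy-4-(TBS-oxy)-3-methylidene-10-[(PMB-oxy)methyl]-2-oxo-2,3,3a,4,5,8,9,11a-octahydrocyclodeca[b]furan-6-carboxylate | C=C1C(=O)O[C@@H]2/C=C(/COCc3ccc(OC)cc3)CC/C=C(/C(=O)OC)[C@H](OC(C)=O)[C@@H](O[Si](C)(C)C(C)(C)C)[C@@H]12 | intermediate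
32 | methyl (3aR,4S,5S,11aR)-5-acetoxy-4-hydroxy-3-methylidene-10-[(PMB-oxy)methyl]-2-oxo-2,3,3a,4,5,8,9,11a-octahydrocyclodeca[b]furan-6-carboxylate | C=C1C(=O)O[C@@H]2/C=C(/COCc3ccc(OC)cc3)CC/C=C(/C(=O)OC)[C@H](OC(C)=O)[C@@H](O)[C@@H]12 | intermediate
33 | methyl (3aS,4S,5S,11aR)-5-acetoxy-3-methylidene-4-(2-methylpropanoyloxy)-10-[(PMB-oxy)methyl]-2-oxo-2,3,3a,4,5,8,9,11a-octahydrocyclodeca[b]furan-6-carboxylate | C=C1C(=O)O[C@@H]2/C=C(/COCc3ccc(OC)cc3)CC/C=C(/C(=O)OC)[C@H](OC(C)=O)[C@@H](OC(=O)C(C)C)[C@@H]12 | intermediate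
34 | CNP0242134.2, methyl (3aS,4S,5S,6E,10E,11aR)-5-acetoxy-10-(hydroxymethyl)-3-methylidene-4-(2-methylpropanoyloxy)-2-oxo-2,3,3a,4,5,8,9,11a-octahydrocyclodeca[b]furan-6-carboxylate | C=C1C(=O)O[C@@H]2/C=C(/CO)CC/C=C(/C(=O)OC)[C@H](OC(C)=O)[C@@H](OC(=O)C(C)C)[C@@H]12 | target

**Step count and risks**

Total step count: 21. Longest linear sequence: 20 steps (steps 1–7 and 9–21; step 8 is a one-step side branch).

Steps most likely to fail:

Step 12 (key step). After the conjugate addition the zwitterion may transfer its silyl group and collapse to an open Michael adduct instead of closing the four-membered ring. The Lewis acid may also strip the PMB ether, and the opening or isomerisation may stop at a deconjugated stage. The fallback sets out from 18 and runs the same two-carbon insertion thermally through an enamine, without Lewis acid. Condensation with pyrrolidine (TiCl4, pyrrolidine, PhMe, 0 °C) should give the less substituted C9=C2 enamine F5. With methyl propiolate 20 (Et2O–MeCN, 23 °C) F5 should undergo [2+2] addition and spontaneous opening of the aminocyclobutene to the ring-expanded dienamine F6. Hydrolysis with aqueous AcOH–NaOAc comes back to the route at 23.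

Step 9. The Claisen shift may fail to keep pace with ketal exchange or hydration by traces of water, or the C5 vinyl group may add to the gold-activated alkyne (enyne cycloisomerisation). The fallback sets out from 13. Hg(OTf)2-catalysed Markovnikov hydration in wet MeCN should give the methyl ketone F1. The allylic iodide F2 is made from alcohol 15 (I2, PPh3, imidazole, CH2Cl2). The kinetic lithium enolate of F1 (LiN(i-Pr)2, THF, −78 °C) is alkylated at C2 with F2 (DMPU, −78 → −40 °C), which comes back to the route at 17.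

Step 10. Intermolecular metathesis (oligomerisation) may outrun closure of the trisubstituted eight-membered ring, and the vinyl group may migrate. The fallback sets out from 17 and moves the ring closure to the C9 carbinol oxidation level. Felkin-type reduction (NaBH4, MeOH, −40 °C) should give mainly the (9S)-carbinol F3, whose configuration is immaterial. Ring-closing metathesis of F3 (second-generation Hoveyda–Grubbs catalyst RuCl2(=CH-2-i-PrOC6H4)(H2IMes), PhMe, high dilution, 80 °C) gives the cyclooctenol F4. Dess–Martin oxidation comes back to the route at 18.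

Further compounds
F1 | step 9 | (4S,5R)-4-[(1S)-1-(tert-butyldimethylsilyloxy)-2-oxopropyl]-5-ethenyloxolan-2-one | C=C[C@H]1OC(=O)C[C@@H]1[C@H](O[Si](C)(C)C(C)(C)C)C(C)=O
F2 | step 9 | 1-({[2-(iodomethyl)prop-2-en-1-yl]oxy}methyl)-4-methoxybenzene | C=C(CI)COCc1ccc(OC)cc1
F3 | step 10 | (4S,5R)-4-[(1S,2S)-1-(TBS-oxy)-2-hydroxy-5-[(PMB-oxy)methyl]hex-5-en-1-yl]-5-ethenyloxolan-2-one | C=C[C@H]1OC(=O)C[C@@H]1[C@H](O[Si](C)(C)C(C)(C)C)[C@@H](O)CCC(=C)COCc1ccc(OC)cc1
F4 | step 10 | (3aS,4S,5S,9aR)-4-(TBS-oxy)-5-hydroxy-8-[(PMB-oxy)methyl]-3a,4,5,6,7,9a-hexahydrocycloocta[b]furan-2(3H)-one | O[C@H]1CC/C(COCc2ccc(OC)cc2)=C\[C@H]2OC(=O)C[C@@H]2[C@@H]1O[Si](C)(C)C(C)(C)C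
F5 | step 12 | (3aS,4S,9aR)-4-(TBS-oxy)-8-[(PMB-oxy)methyl]-5-(pyrrolidin-1-yl)-3a,4,7,9a-tetrahydrocycloocta[b]furan-2(3H)-one | C1CCN(C1)/C2=C/C/C(COCc3ccc(OC)cc3)=C\[C@H]3OC(=O)C[C@@H]3[C@@H]2O[Si](C)(C)C(C)(C)C
F6 | step 12 | methyl (3aS,4S,11aR)-4-(TBS-oxy)-10-[(PMB-oxy)methyl]-2-oxo-5-(pyrrolidin-1-yl)-2,3,3a,4,9,11a-hexahydrocyclodeca[b]furan-6-carboxylate | C1C(=O)O[C@@H]2/C=C(/COCc3ccc(OC)cc3)C/C=C/C(C(=O)OC)=C(/N3CCCC3)[C@@H](O[Si](C)(C)C(C)(C)C)[C@@H]12
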